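**Retrosynthetic overview**
- The butenolide C=C is placed last, by moving the double bond of an α-methylene lactone into the ring; the methylene carbon comes from formaldehyde (carboxylation, then decarboxylative Mannich methylenation).
- The trans-lactone acid precursor comes from a lactone imide by removing the chiral auxiliary and the tert-butyl ester.
- Key C–C bond (carbinol carbon to the carbon that carries the ring CO2H): intermolecular Evans syn-aldol of a succinate-derived (S)-benzyloxazolidinone boron enolate with a C16 ester aldehyde; this sets the only stereocentre of the target.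
- Only one ring is formed: the γ-lactone, by lactonisation of the aldol adduct onto the succinate methyl ester; it is later desaturated to the butenolide.

Assumption: the target is the (R)-enantiomer as drawn; lithium, sodium, magnesium or ammonium salt forms of a numbered compound (and the boron aldolate of 8) that revert on work-up are counted with that compound.

**Route**

Step 1
Reactants: 1 (4S)-4-benzyl-1,3-oxazolidin-2-one; 2 methyl 4-chloro-4-oxobutanoate
Product: 3 (4S)-4-benzyl-3-(4-methoxy-4-oxobutanoyl)-1,3-oxazolidin-2-one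
Conditions: n-BuLi (1.05 equiv), THF, −78 °C, 30 min; then 2 (1.1 equiv), −78 → 0 °C, 1 h
Reagents that add atoms: none
Why: N-acylation of the lithiated oxazolidinone by the acid chloride, which is far more electrophilic than the methyl ester; the auxiliary stereocentre is untouched.

Step 2
Reactants: 4 16-tert-butoxy-16-oxohexadecanoic acid (mono-tert-butyl hexadecanedioate, a stock linker building block)
Product: 5 tert-butyl 16-hydroxyhexadecanoate
Conditions: BH3·SMe2 (1.5 equiv), THF, 0 °C → rt, 4 h; MeOH quench, evaporate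
Reagents that add atoms: none
Why: chemoselective borane reduction of the carboxylic acid (via the acyloxyborane), which is much faster than reduction of the tert-butyl ester.

Step 3
Reactants: 5 tert-butyl 16-hydroxyhexadecanoate
Product: 6 tert-butyl 16-oxohexadecanoate
Conditions: 2,2,6,6-tetramethylpiperidin-1-oxyl (TEMPO, 10 mol %), PhI(OAc)2 (1.1 equiv), CH2Cl2, rt, 3 h; used directly
Reagents that add atoms: none
Why: oxoammonium (TEMPO) oxidation of a primary alcohol stops at the aldehyde under anhydrous conditions and leaves the ester alone.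

Step 4 (key step)
Reactants: 3 (4S)-4-benzyl-3-(4-methoxy-4-oxobutanoyl)-1,3-oxazolidin-2-one; 6 tert-butyl 16-oxohexadecanoate
Product: 9 tert-butyl 15-[(2R,3S)-3-{[(4S)-4-benzyl-2-oxo-1,3-oxazolidin-3-yl]carbonyl}-5-oxooxolan-2-yl]pentadecanoate, via Z-dibutylboron enolate 7 (not isolated), via syn-aldol adduct 8 (not isolated)
Conditions: 3, Bu2BOTf (1.15 equiv), i-Pr2NEt (1.3 equiv), CH2Cl2, −78 → 0 °C, 45 min; 6 (1.05 equiv), −78 °C 1 h → 0 °C 2 h; pH 7 phosphate buffer, MeOH, 30 % H2O2, 0 °C; crude, pyridinium p-toluenesulfonate (10 mol %), toluene, 50 °C, 2 h; chromatography to a single diastereomer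
Reagents that add atoms: none
Why: Evans syn-aldol: the Z-boron enolate reacts through a chair Zimmerman–Traxler transition state on the face away from the benzyl group, setting the carbinol carbon R (α-carbon S), and the γ-hydroxy methyl ester then lactonises to the trans-lactone.

Step 5
Reactants: 9 tert-butyl 15-[(2R,3S)-3-{[(4S)-4-benzyl-2-oxo-1,3-oxazolidin-3-yl]carbonyl}-5-oxooxolan-2-yl]pentadecanoate
Product: 11 (2R,3S)-2-(15-tert-butoxy-15-oxopentadecyl)-5-oxooxolane-3-carboxylic acid, via peroxy acid 10 (not isolated)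
Conditions: LiOH·H2O (2 equiv), 30 % H2O2 (5 equiv), THF–H2O 3:1, 0 °C, 1.5 h; aq. Na2SO3; CH2Cl2 extraction recovers 1; 1 M HCl to pH 2, EtOAc
Reagents that add atoms: hydrogen peroxide, OO
Why: hydroperoxide cleavage of the exocyclic imide carbonyl (Evans auxiliary removal) is selective, the tert-butyl ester is inert, and any opened lactone recloses at pH 2; no stereocentre is affected.

Step 6
Reactants: 11 (2R,3S)-2-(15-tert-butoxy-15-oxopentadecyl)-5-oxooxolane-3-carboxylic acid
Product: 12 (2R,3S)-2-(14-carboxytetradecyl)-5-oxooxolane-3-carboxylic acid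
Conditions: CF3CO2H–CH2Cl2 1:3, rt, 2 h; evaporate with toluene
Reagents that add atoms: none
Why: acidolysis of the tert-butyl ester (loss of isobutene via the tert-butyl cation) before the hot basic carboxylation, which a free carboxylate tolerates better than an ester; the lactone and stereocentres are acid-stable.

Step 7
Reactants: 12 (2R,3S)-2-(14-carboxytetradecyl)-5-oxooxolane-3-carboxylic acid
Product: 13 (2R,3S)-2-(14-carboxytetradecyl)-5-oxooxolane-3,4-dicarboxylic acid (C4 epimers, crude)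
Conditions: MeOMgOCO2Me (2 M in DMF, 40 equiv), 135 °C, 48 h, N2; pour into cold 6 M HCl, EtOAc; used at once
Reagents that add atoms: methyl magnesium carbonate (methoxymagnesium methyl carbonate), COC(=O)O[Mg]OC
Why: Stiles carboxylation: the lactone α-carbon is carboxylated because the product is held as a magnesium chelate with the neighbouring carboxylate, while simple carboxylates do not react; this is the standard activation used for paraconic acids.

Step 8
Reactants: 13 (2R,3S)-2-(14-carboxytetradecyl)-5-oxooxolane-3,4-dicarboxylic acid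
Product: 15 (2R,3S)-2-(14-carboxytetradecyl)-4-methylidene-5-oxooxolane-3-carboxylic acid, via Mannich base 14 (not isolated)
Conditions: 37 % aq. HCHO, PhNHMe, NaOAc, AcOH, rt, 2 h; 1 M HCl, EtOAc; recrystallise
Reagents that add atoms: formaldehyde, C=O
Why: Mannich reaction of the malonic half-acid with the in situ iminium ion, then decarboxylative elimination of N-methylaniline, gives the exocyclic methylene under mildly acidic conditions; C2 is untouched.

Step 9
Reactants: 15 (2R,3S)-2-(14-carboxytetradecyl)-4-methylidene-5-oxooxolane-3-carboxylic acid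
Product: 18 (2R)-2-(14-carboxytetradecyl)-4-methyl-5-oxo-2,5-dihydrofuran-3-carboxylic acid, via exo-methylene mixed anhydride 16 (not isolated), via butenolide mixed anhydride 17 (not isolated)
Conditions: Ac2O (neat), 120 °C, 2 h, N2; evaporate; THF–H2O 4:1, 45 °C, 3 h; recrystallise; check er by chiral HPLC
Reagents that add atoms: none
Why: in the mixed anhydride the ring C3–H is α to an activated acyl group and allylic, so thermal enolisation and γ-reprotonation (a 1,3-prototropic shift, the classical protolichesterinic-to-lichesterinic acid isomerisation) move the double bond into the ring without base touching the C2–H stereocentre, and aqueous THF then hydrolyses the anhydrides.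

**Compound list**

1 | (4S)-4-benzyl-1,3-oxazolidin-2-one | O=C1N[C@@H](Cc2ccccc2)CO1 | starting material
2 | methyl 4-chloro-4-oxobutanoate | COC(=O)CCC(=O)Cl | starting material
3 | (4S)-4-benzyl-3-(4-methoxy-4-oxobutanoyl)-1,3-oxazolidin-2-one | COC(=O)CCC(=O)N1[C@@H](Cc2ccccc2)COC1=O | intermediate
4 | 16-tert-butoxy-16-oxohexadecanoic acid | CC(C)(C)OC(=O)CCCCCCCCCCCCCCC(=O)O | starting material
5 | tert-butyl 16-hydroxyhexadecanoate | CC(C)(C)OC(=O)CCCCCCCCCCCCCCCO | intermediate
6 | tert-butyl 16-oxohexadecanoate | CC(C)(C)OC(=O)CCCCCCCCCCCCCCC=O | intermediate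
7 | (4S)-4-benzyl-3-[(1Z)-1-(dibutylboranyloxy)-4-methoxy-4-oxobut-1-en-1-yl]-1,3-oxazolidin-2-one | COC(=O)C/C=C(\OB(CCCC)CCCC)N1[C@@H](Cc2ccccc2)COC1=O | intermediate
8 | 1-tert-butyl 19-methyl (16R,17S)-17-{[(4S)-4-benzyl-2-oxo-1,3-oxazolidin-3-yl]carbonyl}-16-hydroxynonadecanedioate | COC(=O)C[C@H](C(=O)N1[C@@H](Cc2ccccc2)COC1=O)[C@H](O)CCCCCCCCCCCCCCC(=O)OC(C)(C)C | intermediate
9 | tert-butyl 15-[(2R,3S)-3-{[(4S)-4-benzyl-2-oxo-1,3-oxazolidin-3-yl]carbonyl}-5-oxooxolan-2-yl]pentadecanoate (trans-lactone) | O=C1C[C@H](C(=O)N2[C@@H](Cc3ccccc3)COC2=O)[C@@H](CCCCCCCCCCCCCCC(=O)OC(C)(C)C)O1 | intermediate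
10 | (2R,3S)-2-(15-tert-butoxy-15-oxopentadecyl)-5-oxooxolane-3-carboperoxoic acid | O=C1C[C@H](C(=O)OO)[C@@H](CCCCCCCCCCCCCCC(=O)OC(C)(C)C)O1 | intermediate
11 | (2R,3S)-2-(15-tert-butoxy-15-oxopentadecyl)-5-oxooxolane-3-carboxylic acid | O=C1C[C@H](C(=O)O)[C@@H](CCCCCCCCCCCCCCC(=O)OC(C)(C)C)O1 | intermediate
12 | (2R,3S)-2-(14-carboxytetradecyl)-5-oxooxolane-3-carboxylic acid | O=C1C[C@H](C(=O)O)[C@@H](CCCCCCCCCCCCCCC(=O)O)O1 | intermediate
13 | (2R,3S)-2-(14-carboxytetradecyl)-5-oxooxolane-3,4-dicarboxylic acid (C4 epimers) | O=C1C(C(=O)O)[C@H](C(=O)O)[C@@H](CCCCCCCCCCCCCCC(=O)O)O1 | intermediate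
14 | (2R,3S)-2-(14-carboxytetradecyl)-4-{[methyl(phenyl)amino]methyl}-5-oxooxolane-3,4-dicarboxylic acid | O=C1C(CN(C)c2ccccc2)(C(=O)O)[C@H](C(=O)O)[C@@H](CCCCCCCCCCCCCCC(=O)O)O1 | intermediate
15 | (2R,3S)-2-(14-carboxytetradecyl)-4-methylidene-5-oxooxolane-3-carboxylic acid | O=C1C(=C)[C@H](C(=O)O)[C@@H](CCCCCCCCCCCCCCC(=O)O)O1 | intermediate
16 | bis(acetic) mixed anhydride of 15 | O=C1C(=C)[C@H](C(=O)OC(C)=O)[C@@H](CCCCCCCCCCCCCCC(=O)OC(C)=O)O1 | intermediate
17 | bis(acetic) mixed anhydride of 18 | CC1=C(C(=O)OC(C)=O)[C@@H](CCCCCCCCCCCCCCC(=O)OC(C)=O)OC1=O | intermediate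
18 | (2R)-2-(14-carboxytetradecyl)-4-methyl-5-oxo-2,5-dihydrofuran-3-carboxylic acid | CC1=C(C(=O)O)[C@@H](CCCCCCCCCCCCCCC(=O)O)OC1=O | target

**Totals and weak points**

Total steps: 9. Longest linear sequence: 8 steps (4 → 5 → 6 → 9 → 11 → 12 → 13 → 15 → 18).

Step 7 is the most likely to fail: the carboxylation needs long heating with a large excess of MeOMgOCO2Me, gives a very polar triacid, and its yields vary. The fallback sets out from 11 and comes back at 15. The dianion of 11 (NaN(SiMe3)2, exactly 2.05 equiv so the ester α-position is spared, THF, −78 °C) is trapped with [Me2N=CH2]I to give (2R,3S,4R)-2-(15-tert-butoxy-15-oxopentadecyl)-4-[(dimethylamino)methyl]-5-oxooxolane-3-carboxylic acid F6. MeI and KHCO3 in MeOH convert it into the trimethylammonium betaine F7, which loses trimethylamine under the same conditions to give (2R,3S)-2-(15-tert-butoxy-15-oxopentadecyl)-4-methylidene-5-oxooxolane-3-carboxylic acid F8. CF3CO2H in CH2Cl2 then removes the tert-butyl ester to give 15.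

Step 9 is next: the thermal double-bond shift may stop short, the anhydrides may hydrolyse sluggishly, and the er could erode. The fallback sets out from 11 and comes back at 18, and builds the ring alkene by selenoxide elimination instead of isomerisation. The dianion of 11 (NaN(SiMe3)2, 2.05 equiv, THF, −78 °C) is methylated with MeI trans to the carboxylate to give (2R,3S,4S)-2-(15-tert-butoxy-15-oxopentadecyl)-4-methyl-5-oxooxolane-3-carboxylic acid F9. A second dianion formation and PhSeBr, again entering anti to the carboxylate, give (2R,3S,4S)-2-(15-tert-butoxy-15-oxopentadecyl)-4-methyl-5-oxo-4-(phenylselanyl)oxolane-3-carboxylic acid F10, in which selenium is cis to the C3–H. 30 % H2O2 in THF at 0 °C gives the selenoxide F11, which undergoes syn-elimination towards that activated C3–H to give (2R)-2-(15-tert-butoxy-15-oxopentadecyl)-4-methyl-5-oxo-2,5-dihydrofuran-3-carboxylic acid F12. CF3CO2H in CH2Cl2 then gives 18 with no base ever applied to the butenolide.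

Step 4 is third: the ester-bearing enolate may give lower diastereoselectivity, the tert-butyl ester meets a boron Lewis acid, and lactonisation may be incomplete. The fallback sets out from 1 (and uses 6) and comes back at 9, carrying the lactone carbonyl as an allyl group. Compound 1 is acylated (n-BuLi, pent-4-enoyl chloride, THF, −78 °C) to (4S)-4-benzyl-3-(pent-4-enoyl)-1,3-oxazolidin-2-one F1. Bu2BOTf and i-Pr2NEt give its Z-dibutylboron enolate F2, which adds to 6 to give the syn-aldol tert-butyl (16R,17S)-17-{[(4S)-4-benzyl-2-oxo-1,3-oxazolidin-3-yl]carbonyl}-16-hydroxyicos-19-enoate F3. O3 in CH2Cl2 at −78 °C gives the ozonide F4; Me2S reduces it to the hydroxy aldehyde, which closes to the lactol tert-butyl 15-[(2R,3S)-3-{[(4S)-4-benzyl-2-oxo-1,3-oxazolidin-3-yl]carbonyl}-5-hydroxyoxolan-2-yl]pentadecanoate F5. TEMPO with PhI(OAc)2 oxidises the lactol to lactone imide 9.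

**Further compounds**

F1 | step 4 | (4S)-4-benzyl-3-(pent-4-enoyl)-1,3-oxazolidin-2-one | C=CCCC(=O)N1[C@@H](Cc2ccccc2)COC1=O
F2 | step 4 | (4S)-4-benzyl-3-[(1Z)-1-(dibutylboranyloxy)penta-1,4-dien-1-yl]-1,3-oxazolidin-2-one | C=CC/C=C(\OB(CCCC)CCCC)N1[C@@H](Cc2ccccc2)COC1=O
F3 | step 4 | tert-butyl (16R,17S)-17-{[(4S)-4-benzyl-2-oxo-1,3-oxazolidin-3-yl]carbonyl}-16-hydroxyicos-19-enoate | C=CC[C@H](C(=O)N1[C@@H](Cc2ccccc2)COC1=O)[C@H](O)CCCCCCCCCCCCCCC(=O)OC(C)(C)C
F4 | step 4 | tert-butyl (16R,17S)-17-{[(4S)-4-benzyl-2-oxo-1,3-oxazolidin-3-yl]carbonyl}-16-hydroxy-18-(1,2,4-trioxolan-3-yl)octadecanoate (ozonide) | C1OC(C[C@H](C(=O)N2[C@@H](Cc3ccccc3)COC2=O)[C@H](O)CCCCCCCCCCCCCCC(=O)OC(C)(C)C)OO1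
F5 | step 4 | tert-butyl 15-[(2R,3S)-3-{[(4S)-4-benzyl-2-oxo-1,3-oxazolidin-3-yl]carbonyl}-5-hydroxyoxolan-2-yl]pentadecanoate (lactol, anomers) | OC1C[C@H](C(=O)N2[C@@H](Cc3ccccc3)COC2=O)[C@@H](CCCCCCCCCCCCCCC(=O)OC(C)(C)C)O1
F6 | step 7 | (2R,3S,4R)-2-(15-tert-butoxy-15-oxopentadecyl)-4-[(dimethylamino)methyl]-5-oxooxolane-3-carboxylic acid | O=C1[C@@H](CN(C)C)[C@H](C(=O)O)[C@@H](CCCCCCCCCCCCCCC(=O)OC(C)(C)C)O1
F7 | step 7 | (2R,3S,4R)-2-(15-tert-butoxy-15-oxopentadecyl)-5-oxo-4-[(trimethylazaniumyl)methyl]oxolane-3-carboxylate (betaine) | O=C1[C@@H](C[N+](C)(C)C)[C@H](C(=O)[O-])[C@@H](CCCCCCCCCCCCCCC(=O)OC(C)(C)C)O1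
F8 | step 7 | (2R,3S)-2-(15-tert-butoxy-15-oxopentadecyl)-4-methylidene-5-oxooxolane-3-carboxylic acid | O=C1C(=C)[C@H](C(=O)O)[C@@H](CCCCCCCCCCCCCCC(=O)OC(C)(C)C)O1
F9 | step 9 | (2R,3S,4S)-2-(15-tert-butoxy-15-oxopentadecyl)-4-methyl-5-oxooxolane-3-carboxylic acid | O=C1[C@@H](C)[C@H](C(=O)O)[C@@H](CCCCCCCCCCCCCCC(=O)OC(C)(C)C)O1
F10 | step 9 | (2R,3S,4S)-2-(15-tert-butoxy-15-oxopentadecyl)-4-methyl-5-oxo-4-(phenylselanyl)oxolane-3-carboxylic acid | O=C1[C@@](C)([Se]c2ccccc2)[C@H](C(=O)O)[C@@H](CCCCCCCCCCCCCCC(=O)OC(C)(C)C)O1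
F11 | step 9 | (2R,3S,4S)-2-(15-tert-butoxy-15-oxopentadecyl)-4-methyl-5-oxo-4-(phenylseleninyl)oxolane-3-carboxylic acid (selenoxide) | O=C1[C@@](C)([Se](=O)c2ccccc2)[C@H](C(=O)O)[C@@H](CCCCCCCCCCCCCCC(=O)OC(C)(C)C)O1
F12 | step 9 | (2R)-2-(15-tert-butoxy-15-oxopentadecyl)-4-methyl-5-oxo-2,5-dihydrofuran-3-carboxylic acid | CC1=C(C(=O)O)[C@@H](CCCCCCCCCCCCCCC(=O)OC(C)(C)C)OC1=O
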